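A single rate constant is the pitfall in these flasks: the spring run and the winter run carry the same free catalyst for the same 23 min, yet they do not return one constant.

| flask | starting material | partner | free catalyst | time |
|---|---|---|---|---|
| winter | 120 mM | 180 mM | 9.60 mM |  |
| summer | 120 mM | 180 mM | 14.0 mM |  |
| spring | 120 mM | 90.0 mM | 9.60 mM |  |
| midnight | 360 mM | 180 mM | 9.60 mM |  |
| noon | 120 mM | 52.0 mM | 9.60 mM | 23 min |

- winter run (time / min: [starting material] / mM): 0.92: 120.0; 1.6: 119.1; 2.7: 117.3; 4.6: 110.7; 7.9: 96.4; 13: 72.7; 23: 38.6
- summer run (time / min: [starting material] / mM): 0.92: 119.6; 1.6: 119.1; 2.7: 114.7; 4.6: 107.0; 7.9: 87.3; 13: 60.1; 23: 28.2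
- spring run (time / min: [starting material] / mM): 0.92: 119.4; 1.6: 119.9; 2.7: 118.3; 4.6: 116.1; 7.9: 107.7; 13: 96.1; 23: 75.5
- midnight run (time / min: [starting material] / mM): 0.92: 358.6; 1.6: 356.8; 2.7: 348.3; 4.6: 327.4; 7.9: 278.7; 13: 223.6; 23: 187.7

(scatter of a reading: 0.4 mM)

* the exponent of [free catalyst] in the starting rate at the charge of the winter run (at the point where two percent of the starting material have become product)
* the exponent of [starting material] in the starting rate at the charge of the winter run (at the point where two percent of the starting material have become product) (one fixed amount of product, the same in the runs compared)
* starting material in the noon run at 23 min, as a share of the starting material charged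

- Overall: starting material + partner -> product, with free catalyst as catalyst.
- Constant volume, constant temperature.
- An order is taken over about fifteen percent of the charge, up and down.

My reckoning takes the rate as proportional to starting material and to partner, with a coefficient free to change in time. Each run then gives an exposure, the time integral of that coefficient:

exposure = ln[(starting material ÷ its charge) ÷ (partner ÷ its charge)] ÷ (charge of starting material − charge of partner)

At 23 min the spring run reads 0.00729 mM⁻¹ with 44.5 mM of product. The winter run reads more, 0.00887 mM⁻¹, with 81.4 mM. A straight line through these two readings treats product as a correction to a product-free exposure of 0.00538 mM⁻¹.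

Partner is the limiting reagent of the noon flask, whose starting material cannot fall below 56.7% of its charge. Assuming product reaches half the partner charge, the line gives an exposure of 0.00650 mM⁻¹. The givens then fold into one number:

stretch = exposure × (charge of starting material − charge of partner) = 0.442

This stretch is the logarithm of how far the ratio of starting material to partner has climbed above its charged value. In the noon flask that ratio becomes 3.59, which leaves 94.3 mM of starting material, or 78.5%. Product then comes to half the partner charge, as assumed.

Is one number enough? The same line, carried to the midnight run, predicts 189.5 mM at 23 min against a reading of 187.7 mM. The miss is 0.959%: close, but outside the scatter of 0.4 mM.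

The forecast gave 0.92, 0.7 and 78.6%, the last from an extrapolated exposure that, in its words, “leaves about 94 mM”.

The simulation gives 0.54, 0.59 and 78.4%.

    2 active catalyst ⇌ catalyst dimer, settled at all times (9050 L mol⁻¹)
    catalyst dimer + starting material + partner → product + catalyst dimer (78.00 L² mol⁻² min⁻¹)
    free catalyst → active catalyst (0.1458 min⁻¹)
    starting material + partner + product → 2 product (3.516 L² mol⁻² min⁻¹)

In the noon flask free catalyst went over to active catalyst with a lifetime of 6.86 min, and 0.336 mM of it stood at 23 min, while the catalyst dimer formed from active catalyst turned over starting material and partner and the product step ran beside it as product grew. At 23 min the noon flask held 26.1 mM of partner, a stretch of 0.447 against the reckoned 0.442. The spring run, where product reached half its starting material at 34.9 min, stood at a stretch of 0.405.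

The data are calculated with made-up constants; noise was put on by code.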